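**Retrosynthetic overview**

- The target is reached from a 20-membered trimethyl ether cycloalkene by alkene hydrogenation and BBr3 demethylation.
- The strategy rests on the unfunctionalised fourteen-carbon chain from C6 of ring B (dihydroxy ring) to C3 of ring A (monohydroxy ring). Its C3–C4 bond (counted from ring B) is made by SO2 extrusion from a 21-membered thiacyclophane S,S-dioxide (Ramberg–Bäcklund ring contraction).
- The 21-membered ring is closed at sulfur: a thiolate, made by AcSH addition to the ring B allyl group, displaces the bromide at the end of the ring A C11 chain.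
- The open-chain diaryl ether comes from Ullmann coupling of 2-allyl-4,6-dimethoxyphenol (O-allylation and Claisen rearrangement of 2,4-dimethoxyphenol) with 11-(3-bromo-5-methoxyphenyl)undecan-1-ol (B-alkyl Suzuki coupling of 3,5-dibromoanisole with 10-undecen-1-ol).
- Ring order: rings A and B are bought, the 21-membered thiacycle is formed in step 7, and it is contracted to the 20-membered carbocycle in step 9.

Key step: step 9

Remark on the chemistry: ring A carries OH at C1, the chain at C3 and the ether oxygen at C5; ring B carries the ether oxygen at C1, OH at C2 and C4 and the chain at C6. The target has no stereocentre. The alkene from step 9 is expected as an E/Z mixture (drawn E) and both isomers converge in step 10.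

**Route**

Step 1
Reactants: 1 2,4-dimethoxyphenol; 2 allyl bromide
Product: 3 1-(allyloxy)-2,4-dimethoxybenzene
Conditions: K2CO3, acetone, reflux
Reagents that add atoms: none
Why: Williamson ether synthesis, in which the phenoxide displaces the allylic bromide by SN2 and O-alkylation dominates in acetone with carbonate base.

Step 2
Reactants: 3 1-(allyloxy)-2,4-dimethoxybenzene
Product: 5 2-allyl-4,6-dimethoxyphenol, via 6-allyl-2,4-dimethoxycyclohexa-2,4-dienone 4 (not isolated)
Conditions: PhNEt2, 200 °C, sealed tube, Ar
Reagents that add atoms: none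
Why: Aromatic Claisen rearrangement ([3,3]-sigmatropic shift) should place the allyl group on C6, the only unsubstituted ortho carbon (C2 and the para carbon C4 carry OMe), after which dienone 4 tautomerises to the phenol.

Step 3
Reactants: 6 10-undecen-1-ol; 7 3,5-dibromoanisole
Product: 9 11-(3-bromo-5-methoxyphenyl)undecan-1-ol, via alkylborane 8 (not isolated)
Conditions: 9-BBN (2.2 equiv), THF, 0 °C → rt; then 7 (3 equiv), PdCl2(dppf) (cat.), aq. K3PO4, THF/DMF, 60 °C
Reagents that add atoms: none
Why: Anti-Markovnikov hydroboration followed by B-alkyl Suzuki–Miyaura coupling should transfer the primary alkyl group to one C–Br bond of 7, double coupling being limited by the excess of dibromide, while the hydroxyl is held as its B-alkoxy-9-BBN ester and released on work-up.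

Step 4
Reactants: 5 2-allyl-4,6-dimethoxyphenol; 9 11-(3-bromo-5-methoxyphenyl)undecan-1-ol
Product: 10 11-[3-(2-allyl-4,6-dimethoxyphenoxy)-5-methoxyphenyl]undecan-1-ol
Conditions: CuI (cat.), picolinic acid (cat.), K3PO4, DMSO, 90 °C, Ar
Reagents that add atoms: none
Why: Ullmann-type copper-catalysed C–O coupling with picolinic acid as ligand is suited to ortho,ortho-disubstituted phenols and an unhindered aryl bromide, and the phenoxide should be arylated much faster than the primary alcohol.

Step 5
Reactants: 10 11-[3-(2-allyl-4,6-dimethoxyphenoxy)-5-methoxyphenyl]undecan-1-ol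
Product: 11 1-allyl-2-[3-(11-bromoundecyl)-5-methoxyphenoxy]-3,5-dimethoxybenzene
Conditions: CBr4, PPh3, CH2Cl2, 0 °C → rt
Reagents that add atoms: carbon tetrabromide, BrC(Br)(Br)Br
Why: Appel reaction, in which bromide displaces the primary alkoxyphosphonium by SN2 under neutral conditions that leave the allyl group and the aryl ethers untouched.

Step 6
Reactants: 11 1-allyl-2-[3-(11-bromoundecyl)-5-methoxyphenoxy]-3,5-dimethoxybenzene
Product: 12 S-(3-{2-[3-(11-bromoundecyl)-5-methoxyphenoxy]-3,5-dimethoxyphenyl}propyl) ethanethioate
Conditions: AcSH (3 equiv), AIBN (cat.), degassed toluene, 75 °C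
Reagents that add atoms: thioacetic acid, CC(=O)S
Why: Radical thiol–ene addition, in which the acetylthiyl radical adds to the terminal alkene carbon (anti-Markovnikov) and the secondary radical abstracts hydrogen from AcSH, while the primary bromide is inert to thiyl radicals.

Step 7
Reactants: 12 S-(3-{2-[3-(11-bromoundecyl)-5-methoxyphenoxy]-3,5-dimethoxyphenyl}propyl) ethanethioate
Product: 14 21-membered cyclic sulfide (thiacyclophane trimethyl ether: ring B C6–(CH2)3–S–(CH2)11–C3 ring A), via potassium thiolate 13 (not isolated)
Conditions: K2CO3, degassed MeOH/THF, syringe-pump addition of 12 to high dilution, rt → 40 °C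
Reagents that add atoms: none
Why: Methanolysis of the thioacetate releases thiolate 13 at low stationary concentration, and intramolecular SN2 attack of this soft nucleophile on the unhindered primary bromide should close the 21-membered ring (macrocyclic thioether formation by thiolate alkylation).

Step 8
Reactants: 14 21-membered cyclic sulfide
Product: 16 21-membered cyclic sulfone (thiacyclophane S,S-dioxide trimethyl ether), via cyclic sulfoxide 15 (not isolated)
Conditions: mCPBA (2.3 equiv), CH2Cl2, 0 °C → rt
Reagents that add atoms: 3-chloroperoxybenzoic acid, O=C(OO)c1cccc(Cl)c1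
Why: Peracid oxidation of a dialkyl sulfide through the sulfoxide to the sulfone is much faster than attack on the methoxylated arenes, so stoichiometry and low temperature should control it.

Step 9
Reactants: 16 21-membered cyclic sulfone
Product: 19 20-membered cycloalkene trimethyl ether with the C3=C4 double bond, via alpha-bromosulfone 17 (not isolated), via episulfone 18 (not isolated)
Conditions: KOH/Al2O3, CBr2F2, t-BuOH/CH2Cl2, 5 °C → rt
Reagents that add atoms: none
Why: Ramberg–Bäcklund reaction with in situ halogenation: KOH on Al2O3 deprotonates one α-CH2 of 16, the carbanion takes bromine from CBr2F2 to give 17, α′-deprotonation and 1,3-displacement of bromide give episulfone 18, and cheletropic loss of SO2 forms the C3=C4 bond. The closest known reaction type is the Ramberg–Bäcklund contraction of macrocyclic thiacyclophane S,S-dioxides to cycloalkenes. The 20-membered carbocycle is closed by contraction of the existing 21-membered ring, through a 3-exo-tet closure to the thiirane dioxide followed by extrusion, so no end-to-end C–C macrocyclisation is needed. No stereocentre survives, since the two episulfone carbons are transient and the alkene geometry is erased in step 10. The step needs halogenation only α to sulfur, which is secured because the two SO2–CH2 groups are the only acidic C–H bonds in 16, and either α carbon leads to the same alkene. CBr2F2 is chosen because the difluorocarbene it releases adds poorly to a 1,2-dialkyl alkene, which should limit carbene adducts.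

Step 10
Reactants: 19 20-membered cycloalkene trimethyl ether
Product: 20 20-membered saturated macrocycle trimethyl ether
Conditions: H2 (1 atm), Pd/C, EtOAc, rt
Reagents that add atoms: none
Why: Heterogeneous catalytic hydrogenation saturates the 1,2-disubstituted alkene of either geometry, and the molecule holds no hydrogenolysable benzylic C–O bond.

Step 11
Reactants: 20 20-membered saturated macrocycle trimethyl ether
Product: 22 target CNP0173380.0 (macrocyclic triphenol), via tris(dibromoboryl) ether 21 (not isolated)
Conditions: BBr3 (6 equiv), CH2Cl2, −78 °C → rt; then H2O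
Reagents that add atoms: none
Why: Lewis acid mediated aryl methyl ether cleavage, in which BBr3 coordinates each methoxy oxygen and bromide removes the methyl group by SN2 to give aryloxyboranes that hydrolyse on work-up, while the diaryl ether has no sp3 C–O bond and should persist.

**Compound list**

1 | 2,4-dimethoxyphenol | COc1ccc(O)c(OC)c1 | starting material
2 | allyl bromide | C=CCBr | starting material
3 | 1-(allyloxy)-2,4-dimethoxybenzene | C=CCOc1ccc(OC)cc1OC | intermediate
4 | 6-allyl-2,4-dimethoxycyclohexa-2,4-dienone (Claisen dienone, not isolated) | O=C1C(OC)=CC(OC)=CC1CC=C | intermediate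
5 | 2-allyl-4,6-dimethoxyphenol | C=CCc1cc(OC)cc(OC)c1O | intermediate
6 | 10-undecen-1-ol | C=CCCCCCCCCCO | starting material
7 | 3,5-dibromoanisole | COc1cc(Br)cc(Br)c1 | starting material
8 | B-[11-(9-borabicyclo[3.3.1]nonan-9-yloxy)undecyl]-9-borabicyclo[3.3.1]nonane (alkylborane, not isolated) | C1CC2CCCC(C1)B2CCCCCCCCCCCOB1C2CCCC1CCC2 | intermediate
9 | 11-(3-bromo-5-methoxyphenyl)undecan-1-ol | COc1cc(Br)cc(CCCCCCCCCCCO)c1 | intermediate
10 | 11-[3-(2-allyl-4,6-dimethoxyphenoxy)-5-methoxyphenyl]undecan-1-ol | COc1cc(CCCCCCCCCCCO)cc(Oc2c(OC)cc(OC)cc2CC=C)c1 | intermediate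
11 | 1-allyl-2-[3-(11-bromoundecyl)-5-methoxyphenoxy]-3,5-dimethoxybenzene | COc1cc(CCCCCCCCCCCBr)cc(Oc2c(OC)cc(OC)cc2CC=C)c1 | intermediate
12 | S-(3-{2-[3-(11-bromoundecyl)-5-methoxyphenoxy]-3,5-dimethoxyphenyl}propyl) ethanethioate | COc1cc(CCCCCCCCCCCBr)cc(Oc2c(OC)cc(OC)cc2CCCSC(C)=O)c1 | intermediate
13 | potassium 3-{2-[3-(11-bromoundecyl)-5-methoxyphenoxy]-3,5-dimethoxyphenyl}propane-1-thiolate (not isolated) | COc1cc(CCCCCCCCCCCBr)cc(Oc2c(OC)cc(OC)cc2CCC[S-])c1.[K+] | intermediate
14 | 21-membered cyclic sulfide: ring B C6–(CH2)3–S–(CH2)11–C3 ring A, rings joined by the C1(B)–O–C5(A) ether, OMe at A-1, B-2 and B-4 | COc1cc2cc(c1)Oc1c(OC)cc(OC)cc1CCCSCCCCCCCCCCC2 | intermediate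
15 | corresponding cyclic sulfoxide (not isolated) | COc1cc2cc(c1)Oc1c(OC)cc(OC)cc1CCCS(=O)CCCCCCCCCCC2 | intermediate
16 | 21-membered cyclic sulfone (thiacyclophane S,S-dioxide trimethyl ether) | COc1cc2cc(c1)Oc1c(OC)cc(OC)cc1CCCS(=O)(=O)CCCCCCCCCCC2 | intermediate
17 | alpha-bromosulfone, bromine drawn on the alpha carbon of the long chain; the regioisomer gives the same episulfone (not isolated) | COc1cc2cc(c1)Oc1c(OC)cc(OC)cc1CCCS(=O)(=O)C(Br)CCCCCCCCCC2 | intermediate
18 | episulfone (thiirane 1,1-dioxide spanning chain carbons C3 and C4, not isolated) | COc1cc2cc(c1)Oc1c(OC)cc(OC)cc1CCC1C(CCCCCCCCCC2)S1(=O)=O | intermediate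
19 | 20-membered cycloalkene trimethyl ether, C3=C4 (E drawn; the Z isomer is expected alongside) | COc1cc2cc(c1)Oc1c(OC)cc(OC)cc1CC/C=C/CCCCCCCCCC2 | intermediate
20 | 20-membered saturated macrocycle trimethyl ether | COc1cc2cc(c1)Oc1c(OC)cc(OC)cc1CCCCCCCCCCCCCC2 | intermediate
21 | tris(dibromoboryl) ether of the triphenol (not isolated) | BrB(Br)Oc1cc2cc(c1)Oc1c(OB(Br)Br)cc(OB(Br)Br)cc1CCCCCCCCCCCCCC2 | intermediate
22 | CNP0173380.0, macrocyclic triphenol | Oc1cc2cc(c1)Oc1c(O)cc(O)cc1CCCCCCCCCCCCCC2 | target

**Step count**

Total steps: 11. Longest linear sequence: 10 steps (1 → 3 → 5 → 10 → 11 → 12 → 14 → 16 → 19 → 20 → 22; step 3 is the side branch).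

**Steps most likely to fail**

1. Step 9 (Ramberg–Bäcklund contraction). Possible failures are repeated α-halogenation, capture of the new alkene by difluorocarbene, or stalled conversion on the solid base. The fallback sets out from 11 and closes the carbocycle by olefin metathesis. Bromide 11 would be coupled with vinylmagnesium bromide under Li2CuCl4 catalysis (THF, −10 °C → rt) to give the diene 1-allyl-2-[3-methoxy-5-(tridec-12-en-1-yl)phenoxy]-3,5-dimethoxybenzene F1. Ring-closing metathesis with the second-generation Grubbs catalyst RuCl2(=CHPh)(SIMes)(PCy3) in dilute CH2Cl2 at reflux should give the 20-membered C2=C3 cycloalkene trimethyl ether F2 as an E/Z mixture. Hydrogenation over Pd/C in EtOAc then gives 20, where the route is rejoined.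

2. Step 7 (thiolate macrocyclisation). Intermolecular alkylation to oligomers or oxidative disulfide formation may outrun ring closure. The fallback sets out from 11 and closes the ring by a radical addition. Bromide 11 would be treated with KSAc in DMF to give the S-alkyl thioacetate S-{11-[3-(2-allyl-4,6-dimethoxyphenoxy)-5-methoxyphenyl]undecyl} ethanethioate F3. Methanolysis (K2CO3, degassed MeOH) gives the thiol 11-[3-(2-allyl-4,6-dimethoxyphenoxy)-5-methoxyphenyl]undecane-1-thiol F4. Photoinitiated intramolecular thiol–ene addition (2,2-dimethoxy-2-phenylacetophenone, 365 nm, dilute degassed THF) should then give the anti-Markovnikov sulfide 14, where the route is rejoined.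

3. Step 4 (Ullmann coupling). Coupling of the doubly ortho-substituted phenoxide may be slow, and at the required temperature the base may move the allyl double bond into conjugation or the electron-rich phenol may be oxidised. The fallback sets out from 9 and makes the C–O bond by oxidative coupling at room temperature. Miyaura borylation of 9 (B2pin2, PdCl2(dppf), KOAc, dioxane, 80 °C) gives the pinacol boronate 11-[3-methoxy-5-(4,4,5,5-tetramethyl-1,3,2-dioxaborolan-2-yl)phenyl]undecan-1-ol F5. Cleavage with NaIO4/NH4OAc in acetone/water gives the boronic acid [3-(11-hydroxyundecyl)-5-methoxyphenyl]boronic acid F6. Chan–Lam coupling of F6 with phenol 5 (Cu(OAc)2, pyridine, 4 Å molecular sieves, air, CH2Cl2, rt) should give 10, where the route is rejoined.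

**Further compounds**

F1 | step 9 | 1-allyl-2-[3-methoxy-5-(tridec-12-en-1-yl)phenoxy]-3,5-dimethoxybenzene | COc1cc(CCCCCCCCCCCC=C)cc(Oc2c(OC)cc(OC)cc2CC=C)c1
F2 | step 9 | 20-membered C2=C3 cycloalkene trimethyl ether (E drawn) | COc1cc2cc(c1)Oc1c(OC)cc(OC)cc1C/C=C/CCCCCCCCCCC2
F3 | step 7 | S-{11-[3-(2-allyl-4,6-dimethoxyphenoxy)-5-methoxyphenyl]undecyl} ethanethioate | COc1cc(CCCCCCCCCCCSC(C)=O)cc(Oc2c(OC)cc(OC)cc2CC=C)c1
F4 | step 7 | 11-[3-(2-allyl-4,6-dimethoxyphenoxy)-5-methoxyphenyl]undecane-1-thiol | COc1cc(CCCCCCCCCCCS)cc(Oc2c(OC)cc(OC)cc2CC=C)c1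
F5 | step 4 | 11-[3-methoxy-5-(4,4,5,5-tetramethyl-1,3,2-dioxaborolan-2-yl)phenyl]undecan-1-ol | COc1cc(B2OC(C)(C)C(C)(C)O2)cc(CCCCCCCCCCCO)c1
F6 | step 4 | [3-(11-hydroxyundecyl)-5-methoxyphenyl]boronic acid | COc1cc(B(O)O)cc(CCCCCCCCCCCO)c1
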